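**Plan**

1. Numbering: each half is numbered as a phthalide (C1–C7a for the half with the 6-hydroxyl, primed for the other). The halves are joined by C7–C6' and C4–C7', so the core is a bicyclo[2.2.2]octene with bridgeheads C4 and C7 and bridges C3a=C7a, C5–C6 and C6'–C7'.
2. Retrosynthetic cuts, in order: both enol-lactone bonds O2–C3 and O2'–C3' (to γ-keto acids), C1'–C7a' (carbon monoxide), C3a'–C7a' (Claisen), C4'–C5' (Wittig), butyl–C3 (cuprate) and the C3a=C7a unsaturation, leading back to a meso dianhydride.
3. Enabling feature: in the primed cyclohexene ring (C3a'–C4'–C5'–C6'–C7'–C7a') C7a' is a carboxyl-level carbon on C7' and C3a' lies α to the C3' ketone carbon, so C3a'–C7a' is the bond of an intramolecular Claisen condensation of an ε-keto ester.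
4. Forward order of rings: the bicyclooctene is bought; a temporary γ-lactone (C5'–O–C6) is closed and later opened; the primed carbocycle closes in the Claisen step; the two butenolide rings close together in the last step.
5. Stereochemistry: C4, C7, C6' and C7' are the all-cis centres of the dianhydride, made single-handed by alkaloid-mediated double methanolysis to a C2-symmetric bis(hemiester); C6–O is set by iodolactonisation from the C6' carboxyl; both Z alkenes result from equilibrating dehydration.

Key step: step 14

Assumption: the commercial dianhydride is the bis-adduct with both anhydride rings syn to the alkene, and the alkaloid-mediated opening follows the usual empirical sense for cis-fused bicyclic anhydrides (quinidine esterifying the carbonyls on C7a and C7'); should the antipode form, quinine would be used in the same step.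

**Route**

Step 1
Reactants: 1 meso dianhydride
Product: 2 C2-symmetric bis(hemiester)
Conditions: quinidine (2.2 equiv), MeOH (6 equiv), toluene, −55 °C; 2 M HCl work-up (alkaloid recovered)
Reagents that add atoms: methanol, CO
Why: Alkaloid-mediated desymmetrising methanolysis of a meso anhydride, in which quinidine acts as a chiral general base and, because the two anhydride rings of 1 are related by a twofold axis, directs methanol to the same enantiotopic carbonyl in each ring (those on C7a and C7'), so that the four existing bridge stereocentres become differentiated in one C2-symmetric enantiomer while a single wrong opening gives only the separable meso isomer.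

Step 2
Reactants: 2 C2-symmetric bis(hemiester)
Product: 3 iodolactone acid
Conditions: I2, KI, NaHCO3, H2O/CH2Cl2, 0 °C to rt, dark; then acidify
Reagents that add atoms: iodine, II
Why: Iodolactonisation, in which the iodonium ion on C5=C6 is opened anti by a syn-disposed carboxylate in a 5-exo closure, placing the new C6–O stereocentre on the face turned to the C6'–C7' bridge and the C5 iodide on the opposite face; the two acids are homotopic so either gives the same product, and the remaining acid lies cis to the iodide and cannot displace it.

Step 3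
Reactants: 3 iodolactone acid
Product: 4 lactone acid
Conditions: Bu3SnH, AIBN (cat.), toluene, 80 °C
Reagents that add atoms: none
Why: Radical chain dehalogenation with the tin hydride should remove the secondary iodide (C5 becomes CH2) without touching the lactone, the esters or the acid.

Step 4
Reactants: 4 lactone acid; 5 butyllithium
Product: 8 butyl ketone, via acid chloride 6 (not isolated), via lithium dibutylcuprate 7 (not isolated)
Conditions: (COCl)2, DMF (cat.), CH2Cl2, 0 °C to rt, evaporate; Bu2CuLi (from 5 and CuI, Et2O, −40 °C), THF, −78 °C; aq. NH4Cl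
Reagents that add atoms: butyllithium 5, [Li]CCCC (butyl group, carried by cuprate 7)
Why: Acyl chloride formation followed by acylation of a Gilman cuprate, which stops at the ketone and leaves the lactone and methyl esters alone at −78 °C; the C3a stereocentre is of no consequence because it becomes sp2 in step 5.

Step 5
Reactants: 8 butyl ketone
Product: 10 enone ester, via chloro ketone 9 (not isolated)
Conditions: SO2Cl2 (1.05 equiv), CH2Cl2, 0 °C to rt; evaporate; DBU (1.2 equiv), CH2Cl2, 0 °C
Reagents that add atoms: none
Why: Acid-catalysed α-chlorination of a ketone with SO2Cl2 proceeds through the more substituted enol and should therefore halogenate the methine C3a in preference to the butyl CH2, after which DBU removes HCl by an E1cB elimination through the C7a ester enolate, the only β-hydrogen available because C4 is a bridgehead.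

Step 6
Reactants: 10 enone ester
Product: 11 dioxolane lactone
Conditions: Me3SiOCH2CH2OSiMe3, Me3SiOTf (cat.), CH2Cl2, −78 to 0 °C
Reagents that add atoms: 1,2-bis(trimethylsilyloxy)ethane, C[Si](C)(C)OCCO[Si](C)(C)C
Why: Silyl-triflate-catalysed dioxolanation under aprotic conditions, as used for 2-acylbenzoates, masks the conjugated C3 ketone so that it survives hydride, ylide and alkoxide and cannot later enolise toward the neighbouring C1 ester.

Step 7
Reactants: 11 dioxolane lactone
Product: 12 lactol
Conditions: i-Bu2AlH (1.05 equiv), CH2Cl2, −78 °C; aq. potassium sodium tartrate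
Reagents that add atoms: none
Why: Partial reduction of a lactone to a lactol, in which one equivalent of i-Bu2AlH at −78 °C gives a stable aluminium hemiacetal at the strained γ-lactone, which is more electrophilic than the conjugated, ketal-flanked C1 ester and the hindered C7a' ester; the anomeric centre formed is lost in step 10.

Step 8
Reactants: 13 hept-1-en-3-one
Product: 14 (3-oxoheptyl)triphenylphosphonium bromide
Conditions: Ph3P·HBr, MeCN, 60 °C
Reagents that add atoms: triphenylphosphine hydrobromide, [Br-].c1ccc(cc1)[PH+](c1ccccc1)c1ccccc1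
Why: Phospha-Michael addition of triphenylphosphine to the protonated enone gives the β-keto phosphonium salt directly.

Step 9
Reactants: 14 (3-oxoheptyl)triphenylphosphonium bromide
Product: 15 dithiane phosphonium bromide
Conditions: HS(CH2)3SH, BF3·OEt2, CH2Cl2, 0 °C to rt
Reagents that add atoms: propane-1,3-dithiol, SCCCS
Why: Lewis-acid-promoted dithioketalisation masks the ketone, which prevents retro-Michael loss of triphenylphosphine when the ylide is formed and provides a mask orthogonal to the dioxolane on C3.

Step 10
Reactants: 12 lactol; 15 dithiane phosphonium bromide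
Product: 17 hydroxy alkene, via phosphorus ylide 16 (not isolated)
Conditions: 15 (3 equiv), KN(SiMe3)2 (2.9 equiv), THF, 0 °C; then 12, −78 to 0 °C; cold aq. NH4Cl quench
Reagents that add atoms: none
Why: Wittig olefination of a lactol through its open hydroxy aldehyde with a non-stabilised ylide forms C4'=C5' (Z, geometry irrelevant) and frees the 6-hydroxyl, while low temperature and a cold quench limit epimerisation at C6' and transesterification of the alkoxide with the C7a' ester.

Step 11
Reactants: 17 hydroxy alkene
Product: 18 silyl ether alkene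
Conditions: t-BuMe2SiOTf, 2,6-lutidine, CH2Cl2, −78 to 0 °C
Reagents that add atoms: tert-butyldimethylsilyl triflate, CC(C)(C)[Si](C)(C)OS(=O)(=O)C(F)(F)F
Why: Silylation of the hindered secondary alcohol with the silyl triflate protects the 6-hydroxyl against alkoxide formation in step 14 and sulfonylation in step 15.

Step 12
Reactants: 18 silyl ether alkene
Product: 19 saturated dithiane
Conditions: TsNHNH2, NaOAc, DME/H2O, 85 °C
Reagents that add atoms: none
Why: Diimide reduction saturates the unhindered disubstituted alkene, is not poisoned by sulfur and leaves the tetrasubstituted, conjugated C3a=C7a alkene alone.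

Step 13
Reactants: 19 saturated dithiane
Product: 20 ε-keto ester (Claisen precursor)
Conditions: MeI, CaCO3, MeCN/H2O (4:1), 45 °C
Reagents that add atoms: water, O
Why: S-Alkylative hydrolysis of the dithiane releases the C3' ketone under buffered, near-neutral conditions that the dioxolane, the silyl ether and the esters tolerate.

Step 14
Reactants: 20 ε-keto ester (Claisen precursor)
Product: 21 enolised 2-pentanoyl cyclohexanone (Claisen product)
Conditions: t-BuOK (3 equiv), THF, 0 °C to rt; AcOH quench
Reagents that add atoms: none
Why: t-BuOK reversibly enolises the C3' ketone on both sides, and the C3a' enolate adds to the C7a' ester carbonyl held cis on the neighbouring C7'; loss of methoxide and deprotonation of the resulting 1,3-diketone, the most acidic species present, draw every equilibrium to the cyclised enolate. The closest known reaction is the base-mediated intramolecular Claisen condensation of an ε-keto ester to a 2-acylcyclohexanone. The primed six-membered ring closes in a 6-exo-trig mode. No stereocentre is created: C6' and C7' come from the dianhydride, and the cis-1,2 relation on the bicyclooctene leaves only the cis ring fusion within reach, so any C7' epimer formed through the ester enolate can return to the cyclising isomer. The selectivity needed is between the two α-carbons of the ketone and between the two esters: the C8' enolate would have to close an eight-membered ring, the conjugated C1 ester sits on the far bridge (seven-membered closure), and the dioxolane keeps the C3 carbonyl from the competing five-membered Claisen closure onto C1. Aldol addition of the C7' ester enolate to the ketone is reversible and should drain into the diketonate.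

Step 15
Reactants: 21 enolised 2-pentanoyl cyclohexanone (Claisen product)
Product: 22 enol triflate
Conditions: Tf2O, i-Pr2NEt, CH2Cl2, −78 °C
Reagents that add atoms: triflic anhydride, O=S(=O)(OS(=O)(=O)C(F)(F)F)C(F)(F)F
Why: O-Sulfonylation of a β-diketone, in which 2-acylcyclohexanones enolise within the ring and triflation of that enol should give the endocyclic tetrasubstituted enol triflate on C7a' with the pentanoyl group intact.

Step 16
Reactants: 22 enol triflate
Product: 23 primed keto ester
Conditions: CO (1 atm), Pd(OAc)2 (10 mol %), dppp, Et3N, MeOH/DMF, 60 °C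
Reagents that add atoms: carbon monoxide, [C-]#[O+]; methanol, CO
Why: Palladium-catalysed alkoxycarbonylation of an enol triflate, in which oxidative addition of zerovalent palladium (formed from Pd(OAc)2 and the phosphine), CO insertion and methanolysis of the acyl palladium install C1' as a methyl ester; any enol lactone formed by internal trapping converges in step 18.

Step 17
Reactants: 23 primed keto ester
Product: 24 bis(keto ester) alcohol
Conditions: 3 M HCl, THF, 45 °C
Reagents that add atoms: water, O
Why: Acid hydrolysis removes the dioxolane and the silyl ether in one operation, releasing the C3 ketone and the 6-hydroxyl.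

Step 18
Reactants: 24 bis(keto ester) alcohol
Product: 25 bis(hydroxy butenolide)
Conditions: LiOH, THF/H2O, rt; then 1 M HCl to pH 2
Reagents that add atoms: lithium hydroxide, [Li+].[OH-]
Why: Saponification of the two γ-keto esters, assisted by the neighbouring ketones and carried out in water so that Claisen-type closure to a cyclopentenedione does not compete, followed by acidification gives the keto acids, which rest as their ring tautomers; the hemiketal centres are lost in step 19.

Step 19
Reactants: 25 bis(hydroxy butenolide)
Product: 26 target CNP0289078.2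
Conditions: TsOH·H2O (cat.), toluene, 4 Å molecular sieves, 80 °C
Reagents that add atoms: none
Why: Acid-catalysed dehydration of γ-hydroxybutenolides to γ-alkylidenebutenolides through acyloxocarbenium ions should give both enol lactones under equilibrating conditions, the Z isomers being favoured because they keep the propyl groups away from C4 and C4', while the bicyclic secondary 6-hydroxyl does not ionise.

**Compound list**

1 | bicyclo[2.2.2]oct-7-ene-2,3,5,6-tetracarboxylic 2,3:5,6-dianhydride, meso, both anhydride rings syn to the alkene | O=C1OC(=O)[C@@H]2[C@H]1[C@@H]3C=C[C@H]2[C@H]4C(=O)OC(=O)[C@@H]34 | starting material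
2 | C2-symmetric bis(hemiester), 3,6-bis(methoxycarbonyl)bicyclo[2.2.2]oct-7-ene-2,5-dicarboxylic acid: CO2H on C3a and C6', CO2Me on C7a and C7', all four syn to the C5=C6 alkene | OC(=O)[C@H]1[C@@H](C(=O)OC)[C@H]2C=C[C@@H]1[C@H](C(=O)OC)[C@@H]2C(=O)O | intermediate
3 | iodolactone acid: γ-lactone C5'(=O)–O–C6 with the oxygen on the face of C6 turned to the C6'–C7' bridge, iodine on C5 on the opposite face, CO2H on C3a, CO2Me on C7a and C7' | O=C1O[C@@H]2[C@@H](I)[C@H]3[C@@H](C(=O)O)[C@@H](C(=O)OC)[C@@H]2[C@@H]1[C@H]3C(=O)OC | intermediate
4 | lactone acid: as 3 with C5 as CH2 | O=C1O[C@@H]2C[C@H]3[C@@H](C(=O)O)[C@@H](C(=O)OC)[C@@H]2[C@@H]1[C@H]3C(=O)OC | intermediate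
5 | butyllithium | [Li]CCCC | starting material
6 | acid chloride of 4 (COCl on C3a; not isolated) | O=C1O[C@@H]2C[C@H]3[C@@H](C(=O)Cl)[C@@H](C(=O)OC)[C@@H]2[C@@H]1[C@H]3C(=O)OC | intermediate
7 | lithium dibutylcuprate Bu2CuLi (not isolated) | [Li+].CCCC[Cu-]CCCC | intermediate
8 | butyl ketone: pentanoyl (C3) on C3a, cis to CO2Me on C7a; lactone and C7' ester as in 4 | O=C1O[C@@H]2C[C@H]3[C@@H](C(=O)CCCC)[C@@H](C(=O)OC)[C@@H]2[C@@H]1[C@H]3C(=O)OC | intermediate
9 | chloro ketone: chlorine on C3a, either epimer (not isolated) | O=C1O[C@@H]2C[C@H]3C(Cl)(C(=O)CCCC)[C@@H](C(=O)OC)[C@@H]2[C@@H]1[C@H]3C(=O)OC | intermediate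
10 | enone ester: C3a=C7a alkene with pentanoyl on C3a and CO2Me (C1) on C7a; lactone and C7' ester unchanged | O=C1O[C@@H]2C[C@H]3C(C(=O)CCCC)=C(C(=O)OC)[C@@H]2[C@@H]1[C@H]3C(=O)OC | intermediate
11 | dioxolane lactone: C3 ketone of 10 as 2-butyl-1,3-dioxolane | O=C1O[C@@H]2C[C@H]3C(C4(CCCC)OCCO4)=C(C(=O)OC)[C@@H]2[C@@H]1[C@H]3C(=O)OC | intermediate
12 | lactol: C5' hemiacetal of 11, both anomers | OC1O[C@@H]2C[C@H]3C(C4(CCCC)OCCO4)=C(C(=O)OC)[C@@H]2[C@@H]1[C@H]3C(=O)OC | intermediate
13 | hept-1-en-3-one | C=CC(=O)CCCC | starting material
14 | (3-oxoheptyl)triphenylphosphonium bromide | CCCCC(=O)CC[P+](c1ccccc1)(c1ccccc1)c1ccccc1.[Br-] | intermediate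
15 | [2-(2-butyl-1,3-dithian-2-yl)ethyl]triphenylphosphonium bromide | CCCCC1(CC[P+](c2ccccc2)(c2ccccc2)c2ccccc2)SCCCS1.[Br-] | intermediate
16 | phosphorus ylide of 15 (not isolated) | CCCCC1(CC=P(c2ccccc2)(c2ccccc2)c2ccccc2)SCCCS1 | intermediate
17 | hydroxy alkene: free 6-OH; C6' carries (Z)-CH=CH–CH2–(2-butyl-1,3-dithian-2-yl), cis to CO2Me on C7', both turned to the C5–C6 bridge; C3 dioxolane, C1 methyl ester | CCCCC1(SCCCS1)C/C=C\[C@@H]2[C@H]3C(C(=O)OC)=C(C4(CCCC)OCCO4)[C@H](C[C@H]3O)[C@@H]2C(=O)OC | intermediate
18 | silyl ether alkene: 6-O-tert-butyldimethylsilyl ether of 17 | CCCCC1(SCCCS1)C/C=C\[C@@H]2[C@H]3C(C(=O)OC)=C(C4(CCCC)OCCO4)[C@H](C[C@H]3O[Si](C)(C)C(C)(C)C)[C@@H]2C(=O)OC | intermediate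
19 | saturated dithiane: 18 with C4'–C5' reduced | CCCCC1(SCCCS1)CCC[C@@H]2[C@H]3C(C(=O)OC)=C(C4(CCCC)OCCO4)[C@H](C[C@H]3O[Si](C)(C)C(C)(C)C)[C@@H]2C(=O)OC | intermediate
20 | ε-keto ester (Claisen precursor): C6' carries (CH2)3C(=O)Bu, C7' carries CO2Me (cis), C3 dioxolane, C1 methyl ester, 6-OTBS | CCCCC(=O)CCC[C@@H]1[C@H]3C(C(=O)OC)=C(C4(CCCC)OCCO4)[C@H](C[C@H]3O[Si](C)(C)C(C)(C)C)[C@@H]1C(=O)OC | intermediate
21 | Claisen product: primed ring closed as the enolised 1,3-diketone, enol OH on C7a', pentanoyl on C3a' | OC2=C(C(=O)CCCC)CC[C@@H]1[C@H]3C(C(=O)OC)=C(C4(CCCC)OCCO4)[C@H](C[C@H]3O[Si](C)(C)C(C)(C)C)[C@H]21 | intermediate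
22 | enol triflate: OTf on C7a', pentanoyl on C3a' | O=S(=O)(C(F)(F)F)OC2=C(C(=O)CCCC)CC[C@@H]1[C@H]3C(C(=O)OC)=C(C4(CCCC)OCCO4)[C@H](C[C@H]3O[Si](C)(C)C(C)(C)C)[C@H]21 | intermediate
23 | primed keto ester: CO2Me (C1') on C7a', pentanoyl on C3a'; C3 dioxolane, C1 methyl ester, 6-OTBS | COC(=O)C2=C(C(=O)CCCC)CC[C@@H]1[C@H]3C(C(=O)OC)=C(C4(CCCC)OCCO4)[C@H](C[C@H]3O[Si](C)(C)C(C)(C)C)[C@H]21 | intermediate
24 | bis(keto ester) alcohol: pentanoyl/CO2Me pairs on C3a/C7a and C3a'/C7a', free 6-OH | COC(=O)C2=C(C(=O)CCCC)CC[C@@H]1[C@H]3C(C(=O)OC)=C(C(=O)CCCC)[C@H](C[C@H]3O)[C@H]21 | intermediate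
25 | bis(3-butyl-3-hydroxy butenolide): ring tautomer of the bis(keto acid), epimer mixtures at C3 and C3' | CCCCC1(O)OC(=O)C2=C1CC[C@@H]1[C@H]3C4=C(C(O)(CCCC)OC4=O)[C@H](C[C@H]3O)[C@H]21 | intermediate
26 | CNP0289078.2: (3Z,3'Z,4R,6R,7S,6'S,7'R)-configured hydroxylated phthalide dimer | CCC/C=C1\OC(=O)C2=C1CC[C@@H]1[C@H]3C4=C(/C(=C/CCC)OC4=O)[C@H](C[C@H]3O)[C@H]21 | target

**Step count**

Total: 19 steps. Longest linear sequence: 17 steps (steps 1–7 and 10–19); steps 8–9 prepare the phosphonium salt.

**Steps most likely to fail**

Step 5. The chlorination may go to the butyl α-carbon instead of C3a, or twice, and base may then start condensation of that side chain with the C1 ester. The fallback moves the halogenation to the acid stage, where only one enolisable position exists. It sets out from 4: thionyl chloride gives acid chloride 6, and N-bromosuccinimide with catalytic HBr (Hell–Volhard–Zelinsky conditions) brominates it at C3a to give the bromo acyl chloride F1. Triethylamine then removes HBr across C3a–C7a through the C1 ester enolate to give the alkenoyl chloride F2, and acylation of cuprate 7 at −78 °C returns to the route at 10.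

Step 7. Hydride may also be transferred to a methyl ester, or the lactol may be reduced further to the diol, which would lactonise onto the C7a' ester. The fallback reaches the aldehyde level without a hydride reagent that can touch esters. It sets out from 11: one equivalent of LiOH at 0 °C opens the strained lactone to the lithium hydroxy carboxylate F3, which is silylated on the 6-oxygen in the same flask (t-BuMe2SiOTf, 2,6-lutidine; aqueous K2CO3 work-up, then mild acid) to give the silyloxy acid F4. Coupling with ethanethiol (DCC, DMAP) gives the S-ethyl thioester F5, and Fukuyama reduction (Et3SiH, palladium on carbon) gives the aldehyde F6. Wittig reaction of F6 with ylide 16 returns to the route at 18, the silylation of step 11 being already done.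

Step 1. One of the two openings may be poorly discriminated, or the sparingly soluble dianhydride may react too slowly at low temperature. The fallback replaces asymmetric induction by resolution. It sets out from 1: methanolysis without alkaloid (MeOH, Et3N, rt) gives the two regioisomeric bis(hemiesters), the meso bis(hemiester) F7 and the racemate made up of 2 and the antipode of 2 F8. The racemate is separated by crystallisation and resolved by crystallising the bis(1-phenylethylammonium) salt of 2 F9 (the amine enantiomer to be settled by trial), and acidification returns to the route at 2.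

Further compounds
F1 | step 5 | C3a-bromo acyl chloride (either C3a epimer) | O=C1O[C@@H]2C[C@H]3C(Br)(C(=O)Cl)[C@@H](C(=O)OC)[C@@H]2[C@@H]1[C@H]3C(=O)OC
F2 | step 5 | alkenoyl chloride (C3a=C7a, COCl on C3a, CO2Me on C7a) | O=C1O[C@@H]2C[C@H]3C(C(=O)Cl)=C(C(=O)OC)[C@@H]2[C@@H]1[C@H]3C(=O)OC
F3 | step 7 | lithium hydroxy carboxylate (C5' carboxylate on C6', free 6-OH) | [Li+].[O-]C(=O)[C@@H]1[C@H]3C(C(=O)OC)=C(C4(CCCC)OCCO4)[C@H](C[C@H]3O)[C@@H]1C(=O)OC
F4 | step 7 | silyloxy acid (CO2H on C6', 6-OTBS) | OC(=O)[C@@H]1[C@H]3C(C(=O)OC)=C(C4(CCCC)OCCO4)[C@H](C[C@H]3O[Si](C)(C)C(C)(C)C)[C@@H]1C(=O)OC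
F5 | step 7 | S-ethyl thioester of F4 | CCSC(=O)[C@@H]1[C@H]3C(C(=O)OC)=C(C4(CCCC)OCCO4)[C@H](C[C@H]3O[Si](C)(C)C(C)(C)C)[C@@H]1C(=O)OC
F6 | step 7 | aldehyde (CHO as C5' on C6', 6-OTBS) | O=C[C@@H]1[C@H]3C(C(=O)OC)=C(C4(CCCC)OCCO4)[C@H](C[C@H]3O[Si](C)(C)C(C)(C)C)[C@@H]1C(=O)OC
F7 | step 1 | meso bis(hemiester) (acids on C3a and C7', esters on C7a and C6') | OC(=O)[C@H]1[C@@H](C(=O)OC)[C@H]2C=C[C@@H]1[C@H](C(=O)O)[C@@H]2C(=O)OC
F8 | step 1 | antipode of 2 | OC(=O)[C@@H]1[C@H](C(=O)OC)[C@@H]2C=C[C@H]1[C@@H](C(=O)OC)[C@H]2C(=O)O
F9 | step 1 | bis(1-phenylethylammonium) salt of 2 (one amine enantiomer, its configuration not encoded in the SMILES) | [O-]C(=O)[C@H]1[C@@H](C(=O)OC)[C@H]2C=C[C@@H]1[C@H](C(=O)OC)[C@@H]2C(=O)[O-].CC([NH3+])c1ccccc1.CC([NH3+])c1ccccc1
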